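(The numbers in the tables are simulated with made-up constants; the scatter is artificial.)

Late in a run the rate depends on the nucleophile still free, so I began by counting what each reacted electrophile costs. The electrophile and nucleophile give target and acid set free, and nucleophile can bind that acid as protonated nucleophile or idle adduct.

| flask | electrophile | nucleophile | remark | time |
|---|---|---|---|---|
| Saturday's | 2.5 M | 2.04 M | run made earlier |  |
| Tuesday's | 0.85 M | 2.04 M | run made earlier |  |
| violet | 1.7 M | 2.00 M |  | 15 h |
| green | 1.7 M | 2.70 M |  | 15 h |

| run | time / h | electrophile / % | target / % |
|---|---|---|---|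
| Saturday's | 0.417 | 96.3 | 3.9 |
| Saturday's | 1.00 | 92.0 | 8.3 |
| Saturday's | 2.50 | 83.5 | 16.1 |
| Saturday's | 5.00 | 75.1 | 25.6 |
| Tuesday's | 0.667 | 93.8 | 6.1 |
| Tuesday's | 2.00 | 83.8 | 16.9 |
| Tuesday's | 3.00 | 77.5 | 22.9 |
| Tuesday's | 5.00 | 67.6 | 32.8 |

(each reading ± 0.3 percentage points)

- for acid set free the idle adduct is counted in
- steps that have been proposed: electrophile + nucleophile -> acid set free + target; nucleophile + acid set free <-> protonated nucleophile; nucleophile + acid set free <-> idle adduct

1. part of the electrophile that has reacted at the end, violet
2. part of the electrophile that has reacted at the end, green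
3. what raising the concentration of nucleophile from its lowest to its highest value here does to the part of the electrophile that has reacted (changes below 5 percentage points count as none) (no change / it falls / it rises)

1. Fastest rung: I took the binding of the acid as complete at every reading, so each reacted electrophile cost two nucleophile.

2. Test: I used rate = k·c(electrophile)·c(nucleophile). For the reacted share this integrates to (E − 1)/(ρE − 1), with ρ = 2c(electrophile)/c(nucleophile) and E = exp(k·t·(2c(electrophile) − c(nucleophile))), both concentrations as charged. Target at the last reading gave k = 0.0467 L mol⁻¹ h⁻¹ for Saturday's run and 0.0460 L mol⁻¹ h⁻¹ for Tuesday's. Counting one for one, the same readings gave 0.0351 L mol⁻¹ h⁻¹ and 0.0421 L mol⁻¹ h⁻¹, which disagree. I kept the mean of the first pair, the two-for-one constant k = 0.0464 L mol⁻¹ h⁻¹, as a reading with its scatter.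

3. Middle rung: the inverse of k·c(nucleophile) at the start was 10.8 h for violet and 7.99 h for green, both shorter than the 15 h allowed, so the nucleophile spent had to be counted.

4. Slowest rung: I applied the two-for-one count only up to 15 h, as an estimate and not a bound. On it, green's charge matches 1.35 M of electrophile, less than the 1.7 M charged. On this count nucleophile is the limiting reagent in green, and violet's smaller charge matches less still.

5. My reckoning gave 47.1% for violet and 59.8% for green, a rise of 13 percentage points.

The forecast stood slightly lower than mine, at 46.6% and 59.2% with the verdict "it rises", holding that “the acid is effectively fully captured”.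

The flask gave 47.1% for violet and 59.7% for green, so it rises, by 13 points.

    electrophile + nucleophile → acid set free + target (k = 1.28 × 10⁻⁵ L mol⁻¹ s⁻¹)
    nucleophile + acid set free ⇌ protonated nucleophile, settled at all times (K = 110 L mol⁻¹)
    nucleophile + acid set free ⇌ idle adduct, settled at all times (K = 118 L mol⁻¹)

Green ended with 25.0% of its nucleophile free, and the two-for-one count from its result gives 24.8%. With k as read, I reckoned the electrophile's pseudo-first-order constant at that moment in green at 0.0313 h⁻¹, a quarter of my reckoning for the start.

For green read at 40 h, k gives 73.7%. The computed flask gives 74.0%.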